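The readings are calculated with constants of no real substance, and the scatter is random.

The trap in these runs is to read the flattening of the product curve as a ceiling drawing near, when the substrate may simply be falling as a power of the time.

the same everywhere: gas phase 13 mM (held)

|  | substrate | free catalyst | remark | time |
|---|---|---|---|---|
| north-east | 0.15 M | 15 mM | run made earlier |  |
| north-west | 0.60 M | 15 mM | run made earlier |  |
| south | 0.30 M | 30 mM | run made earlier |  |
| flask | 0.30 M | 15 mM |  | 2.5 d |

| run | time / d | product / % | substrate / % |
|---|---|---|---|
| north-east | 0.500 | 52 | 49 |
| north-east | 1.04 | 66 | 36 |
| north-east | 1.67 | 73 | 26 |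
| north-east | 2.08 | 75 | 23 |
| north-east | 2.50 | 78 | 21 |
| north-east | 3.00 | 80 | 17 |
| north-west | 0.500 | 41 | 63 |
| north-west | 1.04 | 55 | 43 |
| north-west | 1.67 | 66 | 34 |
| north-west | 2.08 | 70 | 30 |
| north-west | 2.50 | 72 | 31 |
| north-west | 3.00 | 74 | 26 |
| south | 0.250 | 43 | 59 |
| south | 0.833 | 67 | 34 |
| south | 1.25 | 72 | 27 |
| south | 2.00 | 78 | 22 |
| south | 3.00 | 83 | 16 |

(scatter of a reading: 1.5 percentage points)

- the analysis behind the earlier runs scatters by 1.5 percentage points, standard deviation
- at the start none of the gas phase is in solution

- winter: doubling the amount of free catalyst, all else as stated
- autumn: doubling the saturation concentration of gas phase, all else as stated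
- dawn: doubling the transfer coefficient of the gas phase, all else as stated

1. product at 2.5 d, in percent of the substrate charged
2. the change that raises the amount of product at 2.5 d, in percent of the substrate charged most ("none" if none brings more than 2 percentage points) (winter / autumn / dawn / none)
3. amount of product at 2.5 d, in percent of the substrate charged, after dawn

So I set the substrate column against the time column, from the second row to the last. As a slope of ln(substrate left) against ln(time), the north-east run reads 0.708 and the north-west run 0.475. The south run, with twice the free catalyst, reads 0.588, inside that spread. I take the mean of the first two, 0.592, as the fall exponent n: the power of the time by which the substrate left shrinks on the late readings. These are readings and carry their scatter. Each doubling of the time then keeps 66.3% of the substrate.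

The flask's substrate charge lies between those of the two runs, so at 1.04 d I take their mean, 39.5%. Carried to 2.5 d, that leaves 23.5%. Product and substrate add up close to the charge in these runs, so my figure for the flask is 76.5% product.

The forecast says 75.5%, 1.00 percentage point below mine, with autumn as the best change and 77% after dawn, holding that “gas transfer can limit only the early phase”.

The flask gives 76.6%. Autumn adds 18 points, the most, against 4.5 points for winter and 2.7 points for dawn, which ends at 79.3%.

    2 dissolved gas → homo dimer (k = 5.00 × 10⁻⁴ M⁻¹ s⁻¹)
    substrate + dissolved gas + free catalyst → free catalyst + product (k = 0.240 M⁻² s⁻¹)
    2 free catalyst → spent catalyst (k = 0.00260 M⁻¹ s⁻¹)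
    gas phase ⇌ dissolved gas, rate k4*(csat - [dissolved gas]) (kL = 0.00130 s⁻¹)

The flask stops short of its charge because free catalyst pairs off to spent catalyst (second-order deactivation) and because the reading comes early: without that loss it passes >99.9%, and at 25.0 d it holds 93.8%. Free catalyst then falls about as one over the time, so n is the making constant times dissolved gas over twice the loss constant, 0.588. Under autumn n doubles and the fraction left squares, a gain of 18 points. With the other amounts and the time held, the flask's product moves 5 points from 76.6% at 8.91 mM or 33.1 mM of free catalyst.

At 15 h, n carried back gives 46.8% product. The computed flask holds 52.5%; that reading lies earlier than the stretch n came from.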